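**Plan**
- Cuts: the γ-lactone at C13–C14 and C15–O in one [3+2] event; ring A at C3–C4; the δ-lactone at C19–O(C20); the oxolane at O9–C13 and C9–C11; C10–C1 and C10–C20. This leads back to (S)-carvone, which supplies ring B, C-5, C-17, the C-9 carbonyl and the C-4/C-18/C-19 isopropenyl unit.
- Forward: carvone (ring B) → quaternary C-10 and 6β-oxygen → acetoacetate dianion at C-9, diazo transfer, O–H insertion (spiro oxolan-3-one) → butyrolactone annulation → removal of the C-12 oxygen → δ-lactone → ring A by bridging enolate alkylation → hydrogenation.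
- Enabling feature: C-13 carries the oxolane oxygen O-9 and the carboxyl carbon C-16. With a temporary ketone at C-12 it is a doubly activated methine, so C-13 and the C-16 carbonyl oxygen act as a 1,3-C,O-bisnucleophile toward CH2=CH–SeO2Ph, a two-carbon 1,2-biselectrophile that becomes C-14/C-15.
- Stereochemistry: C-5 from (S)-carvone; C-10 and C-6 by attack anti to the C-5 substituent; C-9 by addition anti to the axial C-1 chain; C-13 by a chiral bifunctional thiourea; C-4 by the geometry of the bridge; C-8 last, by hydroxyl-directed hydrogenation.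

Key step: step 11

Remark: as written, the target has H-5 and C-20 on the same face (cis-fused rings A/B); labdane numbering is used for all intermediates, and β denotes the face of ring B that carries C-20 and H-5.

**Route**

Step 1
Reactants: 1 (S)-(+)-carvone
Product: 3 6-(3-chloropropyl)carvone (chain mainly trans to isopropenyl), via lithium dienolate of carvone 2 (not isolated)
Conditions: LiN(iPr)2, THF, −78 °C; DMPU, then ICH2CH2CH2Cl, −78 → −20 °C
Reagents that add atoms: 1-chloro-3-iodopropane, ClCCCI
Why: Kinetic α′-deprotonation of the enone and enolate alkylation at the iodide terminus place C-1 to C-3 on the future C-10; the C-10 configuration is erased in step 2 and the carvone stereocentre (C-5) is untouched.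

Step 2
Reactants: 3 6-(3-chloropropyl)carvone
Product: 5 6-(3-chloropropyl)-6-(hydroxymethyl)carvone (CH2OH trans to isopropenyl), via lithium enolate of the chloropropyl ketone 4 (not isolated)
Conditions: LiN(iPr)2, THF, −78 °C; then CH2O (gas from cracked paraformaldehyde), −78 °C; aq. NH4Cl
Reagents that add atoms: formaldehyde, C=O
Why: Aldol addition of the tetrasubstituted enolate to formaldehyde creates the quaternary C-10; the electrophile enters anti to the vicinal isopropenyl group, as is usual for second alkylations of 6-substituted carvones, so C-20 is β and the C-1 chain α.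

Step 3
Reactants: 5 6-(3-chloropropyl)-6-(hydroxymethyl)carvone
Product: 6 bis-TBS silyl dienol ether
Conditions: TBSOTf (2.5 equiv), Et3N, CH2Cl2, 0 → 23 °C
Reagents that add atoms: tert-butyldimethylsilyl trifluoromethanesulfonate, CC(C)(C)[Si](C)(C)OS(=O)(=O)C(F)(F)F
Why: Silylation of the primary alcohol and soft enolisation of the enone, which has no α′-hydrogen and therefore loses a γ-hydrogen from C-6 to give the linear silyl dienol ether.

Step 4
Reactants: 6 bis-TBS silyl dienol ether
Product: 7 6β-hydroxy enone (C-20 O-TBS)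
Conditions: mCPBA (1.0 equiv), NaHCO3, CH2Cl2, −40 → 0 °C; aqueous work-up
Reagents that add atoms: 3-chloroperoxybenzoic acid, OOC(=O)c1cccc(Cl)c1
Why: Vinylogous Rubottom oxidation: the peracid attacks the terminal γ-carbon C-6 of the electron-rich dienol ether (faster than the isopropenyl alkene) on the face opposite the vicinal C-5 isopropenyl group and the axial C-1 chain, giving the 6β-alcohol and regenerating the enone.

Step 5
Reactants: 7 6β-hydroxy enone
Product: 8 6β-O-TIPS enone
Conditions: TIPSOTf, 2,6-lutidine, CH2Cl2, 0 °C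
Reagents that add atoms: triisopropylsilyl trifluoromethanesulfonate, CC(C)[Si](OS(=O)(=O)C(F)(F)F)(C(C)C)C(C)C
Why: Silyl ether protection of the secondary allylic alcohol with a group that outlasts the later selective cleavage of the primary TBS ether.

Step 6
Reactants: 8 6β-O-TIPS enone, 9 tert-butyl acetoacetate
Product: 11 δ-hydroxy β-keto ester (C-11 β; 9α-OH), via dilithium dianion of tert-butyl acetoacetate 10 (not isolated)
Conditions: 9, LiN(iPr)2 (2 equiv), THF, 0 °C; anhydrous CeCl3, −78 °C; then 8, −78 → −40 °C; aq. NH4Cl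
Reagents that add atoms: none
Why: Aldol-type 1,2-addition of the dianion γ-carbon to the C-9 carbonyl, which has no α- or α′-hydrogen (CeCl3 suppresses γ-deprotonation and conjugate addition), should occur on the β face, away from the axial C-1 chain on the adjacent C-10, and so sets C-9.

Step 7
Reactants: 11 δ-hydroxy β-keto ester
Product: 12 α-diazo β-keto ester
Conditions: 4-acetamidobenzenesulfonyl azide, Et3N, MeCN, 0 → 23 °C
Reagents that add atoms: 4-acetamidobenzenesulfonyl azide, CC(=O)Nc1ccc(cc1)S(=O)(=O)N=[N+]=[N-]
Why: Regitz diazo transfer to the active methylene C-13 runs under mild amine base, which leaves the tertiary aldol intact.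

Step 8
Reactants: 12 α-diazo β-keto ester
Product: 13 spiro oxolan-3-one tert-butyl ester
Conditions: Rh2(OAc)4 (1 mol %), CH2Cl2, 23 °C
Reagents that add atoms: none
Why: Rhodium carbenoid O–H insertion into the tertiary C-9 hydroxyl closes the five-membered ether (O9–C13) faster than cyclopropanation or C–H insertion; C-13 is an enolisable β-keto ester carbon, so its configuration is immaterial here.

Step 9
Reactants: 14 phenylselenyl bromide, 15 vinylmagnesium bromide
Product: 16 phenyl vinyl selenide
Conditions: THF, 0 °C
Reagents that add atoms: none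
Why: Nucleophilic substitution at selenium by the vinyl Grignard reagent gives the vinyl selenide.

Step 10
Reactants: 16 phenyl vinyl selenide
Product: 17 phenyl vinyl selenone
Conditions: mCPBA (2.5 equiv), CH2Cl2, 0 → 23 °C
Reagents that add atoms: 3-chloroperoxybenzoic acid, OOC(=O)c1cccc(Cl)c1
Why: Twofold oxidation at selenium (selenide to selenoxide to selenone); the vinyl selenoxide cannot undergo syn-elimination and the electron-poor alkene is not epoxidised.

Step 11
Reactants: 13 spiro oxolan-3-one tert-butyl ester, 17 phenyl vinyl selenone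
Product: 19 spiro γ-butyrolactone 12-ketone, via selenonylethyl Michael adduct 18 (not isolated)
Conditions: 17 (1.5 equiv), bifunctional N-[3,5-bis(trifluoromethyl)phenyl]thiourea derived from 9-amino-9-deoxy-epi-quinidine or -epi-quinine (10 mol %; the pseudoenantiomer is selected for the 13S adduct), toluene, −20 → 23 °C; then SiO2, CH2Cl2, 23 °C
Reagents that add atoms: none
Why: The quinuclidine of the catalyst deprotonates C-13–H of 13 (acidified by the C-12 ketone, the C-16 ester and O-9), the thiourea-bound enolate adds through C-13 to the β-carbon of 17 (C13–C14), and in adduct 18 the ester carbonyl oxygen displaces benzeneseleninate from C-15 (C15–O), the dialkoxycarbenium ion then losing isobutylene to give the lactone. The closest known reaction type is the organocatalysed Michael addition/cyclisation of cyclic β-keto tert-butyl esters with vinyl selenones to spirolactones, a formal [3+2] annulation with an ethylene 1,2-dication equivalent. The butyrolactone closes by a 5-exo-tet O-alkylation. The new stereocentre C-13 is set in the C–C bond formation by the catalyst, whose ion pair (thiourea on the 1,3-dicarbonyl enolate, protonated quinuclidine on a selenone oxygen) has to present the acceptor to the face of C-13 syn to C-10; the substrate itself should discriminate little, because both faces of the oxolanone are flanked, by the vinylic C-17 methyl on one side and by C-20 on the other. The step needs C- over O-alkylation and a single addition, secured by the soft acceptor and by the quaternary C-13 of 18 (no second acidic hydrogen, hence no cyclopropane), and it needs closure through the ester and not the ketone oxygen, secured because only the tert-butyl ester can shed a cation and make the O-alkylation irreversible, while C-11 is not enolised by the amine and the β-alkoxy ketone therefore does not open.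

Step 12
Reactants: 19 spiro γ-butyrolactone 12-ketone
Product: 20 12-hydroxy spirolactone (C-12 epimers)
Conditions: NaBH4, MeOH/THF, −40 °C
Reagents that add atoms: none
Why: Borohydride reduction of the ketone is much faster than attack on the lactone at low temperature; the new carbinol centre is removed in step 14, so its configuration is irrelevant.

Step 13
Reactants: 20 12-hydroxy spirolactone
Product: 21 12-O-(imidazol-1-ylthiocarbonyl) derivative
Conditions: 1,1′-thiocarbonyldiimidazole, DMAP (cat.), ClCH2CH2Cl, 60 °C
Reagents that add atoms: 1,1′-thiocarbonyldiimidazole, S=C(n1ccnc1)n1ccnc1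
Why: Neutral thioacylation of the hindered secondary alcohol (first half of a Barton–McCombie deoxygenation) avoids an alkoxide that could trigger retro-aldol cleavage of the β-hydroxy lactone.

Step 14
Reactants: 21 12-O-(imidazol-1-ylthiocarbonyl) derivative
Product: 22 12-deoxy spiro oxolane lactone
Conditions: Bu3SnH, AIBN (cat.), toluene, 90 °C
Reagents that add atoms: none
Why: Barton–McCombie radical deoxygenation removes the temporary C-12 oxygen; the secondary radical should be reduced by the stannane before it can rearrange, and the primary chloride, silyl ethers and alkenes are inert on this time scale.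

Step 15
Reactants: 22 12-deoxy spiro oxolane lactone
Product: 24 C-19 primary alcohol (C-4 epimers), via B-alkyl 9-borabicyclononane adduct 23 (not isolated)
Conditions: 9-BBN, THF, 0 → 23 °C; then 30% H2O2, aq. NaOAc, 0 °C
Reagents that add atoms: hydrogen peroxide, OO
Why: Anti-Markovnikov hydroboration–oxidation: bulky 9-BBN adds to the 1,1-disubstituted isopropenyl group far faster than to the hindered trisubstituted C7=C8 alkene, and buffered peroxide spares the lactone; the new C-4 centre forms as an epimer mixture that converges in step 18.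

Step 16
Reactants: 24 C-19 primary alcohol
Product: 25 C-19 carboxylic acid
Conditions: TEMPO (cat.), PhI(OAc)2, MeCN/pH 7 phosphate buffer, 23 °C
Reagents that add atoms: water, O
Why: Oxoammonium oxidation of the primary alcohol through the aldehyde hydrate to the acid tolerates the alkene, the silyl ethers and the alkyl chloride.

Step 17
Reactants: 25 C-19 carboxylic acid
Product: 27 19,20-δ-lactone (ring A still open; C-4 epimers), via C-20 hydroxy C-19 acid 26 (not isolated)
Conditions: HF·pyridine, pyridine/THF, 0 → 23 °C; then PPTS (cat.), toluene, 50 °C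
Reagents that add atoms: none
Why: The primary TBS ether is cleaved selectively beside the secondary TIPS ether, and the C-19 acid and C-20 alcohol, trans-diequatorial on ring B, close the six-membered ring by acid-catalysed lactonisation.

Step 18
Reactants: 27 19,20-δ-lactone
Product: 29 tricyclic 6-O-TIPS ether (ring A closed), via potassium lactone enolate 28 (not isolated)
Conditions: KN(SiMe3)2, n-Bu4NI (cat.), THF, −78 → 23 °C
Reagents that add atoms: none
Why: Intramolecular 6-exo-tet enolate alkylation at the only enolisable position (C-4; C-13 is quaternary) by C-3 closes ring A as the bridge of a bicyclo[3.3.1] system, which is possible only with the new C3–C4 bond axial on the lactone ring and on the face of the axial C-1 chain, so C-18 becomes α and C-19 β and both C-4 epimers converge.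

Step 19
Reactants: 29 tricyclic 6-O-TIPS ether
Product: 30 7,8-didehydro target (6β-allylic alcohol)
Conditions: HF·pyridine, THF, 23 → 40 °C
Reagents that add atoms: none
Why: Non-basic fluoride desilylation leaves both lactones closed; translactonisation to O-6 is geometrically excluded because C-19 and C-6 are anti across C4–C5.

Step 20
Reactants: 30 7,8-didehydro target
Product: 31 target CNP0393616.2
Conditions: [Ir(cod)(PCy3)(py)]PF6 (10 mol %), H2 (1 atm), CH2Cl2, 23 °C
Reagents that add atoms: none
Why: Hydroxyl-directed homogeneous hydrogenation: the cationic iridium catalyst binds the allylic 6β-OH and delivers H2 to the β face of C7=C8, so H-8 becomes β and C-17 α (trans to the hydroxyl, the outcome known for 3-methylcyclohex-2-enols).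

**Compound list**
1 | (S)-(+)-carvone, (5S)-2-methyl-5-(prop-1-en-2-yl)cyclohex-2-en-1-one | CC1=CC[C@H](C(C)=C)CC1=O | starting material
2 | lithium dienolate of carvone (enolate C9=C10 in labdane numbering) | [Li+].CC1=CC[C@H](C(C)=C)C=C1[O-] | intermediate
3 | 6-(3-chloropropyl)carvone, chain on C-10 trans to the isopropenyl group (main epimer) | CC1=CC[C@H](C(C)=C)[C@@H](CCCCl)C1=O | intermediate
4 | lithium enolate of 3 (tetrasubstituted C9=C10 enolate) | [Li+].CC1=CC[C@H](C(C)=C)C(CCCCl)=C1[O-] | intermediate
5 | 6-(3-chloropropyl)-6-(hydroxymethyl)carvone; quaternary C-10 with CH2OH (C-20) β, trans to the isopropenyl group, and the chloropropyl chain (C-1 to C-3) α | CC1=CC[C@H](C(C)=C)[C@](CO)(CCCCl)C1=O | intermediate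
6 | 9-O-TBS dienol ether (C9=C8, C7=C6) of 5 with C-20 O-TBS | CC=1C=C[C@H](C(C)=C)[C@](CO[Si](C)(C)C(C)(C)C)(CCCCl)C=1O[Si](C)(C)C(C)(C)C | intermediate
7 | 6β-hydroxy enone: C-20 O-TBS ether of 5 carrying a 6β-OH trans to the isopropenyl group | CC1=C[C@@H](O)[C@H](C(C)=C)[C@](CO[Si](C)(C)C(C)(C)C)(CCCCl)C1=O | intermediate
8 | 6β-O-TIPS, 20-O-TBS enone | CC1=C[C@@H](O[Si](C(C)C)(C(C)C)C(C)C)[C@H](C(C)=C)[C@](CO[Si](C)(C)C(C)(C)C)(CCCCl)C1=O | intermediate
9 | tert-butyl acetoacetate (tert-butyl 3-oxobutanoate) | CC(=O)CC(=O)OC(C)(C)C | starting material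
10 | dilithium dianion of tert-butyl acetoacetate | [Li+].[Li+].C=C([O-])C=C([O-])OC(C)(C)C | intermediate
11 | δ-hydroxy β-keto ester: tert-butyl 3-oxobutanoate attached through C-11 to C-9 of ring B, C-11 β and 9-OH α | CC1=C[C@@H](O[Si](C(C)C)(C(C)C)C(C)C)[C@H](C(C)=C)[C@](CO[Si](C)(C)C(C)(C)C)(CCCCl)[C@@]1(O)CC(=O)CC(=O)OC(C)(C)C | intermediate
12 | 13-diazo derivative of 11 | CC1=C[C@@H](O[Si](C(C)C)(C(C)C)C(C)C)[C@H](C(C)=C)[C@](CO[Si](C)(C)C(C)(C)C)(CCCCl)[C@@]1(O)CC(=O)C(=[N+]=[N-])C(=O)OC(C)(C)C | intermediate
13 | spiro oxolan-3-one (O-9 α, C-11 β on C-9) with tert-butyl ester on C-13 (C-13 epimers, enolisable) | CC1=C[C@@H](O[Si](C(C)C)(C(C)C)C(C)C)[C@H](C(C)=C)[C@](CO[Si](C)(C)C(C)(C)C)(CCCCl)[C@@]12CC(=O)C(C(=O)OC(C)(C)C)O2 | intermediate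
14 | phenylselenyl bromide (benzeneselenenyl bromide) | Br[Se]c1ccccc1 | starting material
15 | vinylmagnesium bromide | C=C[Mg]Br | starting material
16 | phenyl vinyl selenide | C=C[Se]c1ccccc1 | intermediate
17 | phenyl vinyl selenone | C=C[Se](=O)(=O)c1ccccc1 | intermediate
18 | Michael adduct: 13 bearing a 2-(phenylselenonyl)ethyl group on C-13, on the face syn to C-10 | CC1=C[C@@H](O[Si](C(C)C)(C(C)C)C(C)C)[C@H](C(C)=C)[C@](CO[Si](C)(C)C(C)(C)C)(CCCCl)[C@@]12CC(=O)[C@@](CC[Se](=O)(=O)c3ccccc3)(C(=O)OC(C)(C)C)O2 | intermediate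
19 | spiro γ-butyrolactone 12-ketone (C-13 as in the target: C-14 syn to C-10, C-16 syn to C-8) | CC1=C[C@@H](O[Si](C(C)C)(C(C)C)C(C)C)[C@H](C(C)=C)[C@](CO[Si](C)(C)C(C)(C)C)(CCCCl)[C@@]12CC(=O)[C@]3(CCOC3=O)O2 | intermediate
20 | 12-hydroxy spirolactone (C-12 epimers) | CC1=C[C@@H](O[Si](C(C)C)(C(C)C)C(C)C)[C@H](C(C)=C)[C@](CO[Si](C)(C)C(C)(C)C)(CCCCl)[C@@]12CC(O)[C@]3(CCOC3=O)O2 | intermediate
21 | 12-O-(imidazol-1-ylthiocarbonyl) derivative of 20 | CC1=C[C@@H](O[Si](C(C)C)(C(C)C)C(C)C)[C@H](C(C)=C)[C@](CO[Si](C)(C)C(C)(C)C)(CCCCl)[C@@]12CC(OC(=S)n3ccnc3)[C@]3(CCOC3=O)O2 | intermediate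
22 | 12-deoxy spiro oxolane lactone (9,13-epoxy-16,15-olide unit complete; isopropenyl, chloropropyl, C7=C8 retained) | CC1=C[C@@H](O[Si](C(C)C)(C(C)C)C(C)C)[C@H](C(C)=C)[C@](CO[Si](C)(C)C(C)(C)C)(CCCCl)[C@@]12CC[C@]3(CCOC3=O)O2 | intermediate
23 | B-(C-19 alkyl)-9-borabicyclo[3.3.1]nonane adduct of 22 (C-4 epimers) | CC1=C[C@@H](O[Si](C(C)C)(C(C)C)C(C)C)[C@H](C(C)CB3C4CCCC3CCC4)[C@](CO[Si](C)(C)C(C)(C)C)(CCCCl)[C@@]12CC[C@]3(CCOC3=O)O2 | intermediate
24 | C-19 primary alcohol (C-4 epimers) | CC1=C[C@@H](O[Si](C(C)C)(C(C)C)C(C)C)[C@H](C(C)CO)[C@](CO[Si](C)(C)C(C)(C)C)(CCCCl)[C@@]12CC[C@]3(CCOC3=O)O2 | intermediate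
25 | C-19 carboxylic acid (C-4 epimers) | CC1=C[C@@H](O[Si](C(C)C)(C(C)C)C(C)C)[C@H](C(C)C(O)=O)[C@](CO[Si](C)(C)C(C)(C)C)(CCCCl)[C@@]12CC[C@]3(CCOC3=O)O2 | intermediate
26 | C-20 hydroxy C-19 acid (C-4 epimers) | CC1=C[C@@H](O[Si](C(C)C)(C(C)C)C(C)C)[C@H](C(C)C(O)=O)[C@](CO)(CCCCl)[C@@]12CC[C@]3(CCOC3=O)O2 | intermediate
27 | 19,20-δ-lactone trans-fused to ring B, 3-chloropropyl chain axial on C-10 (C-4 epimers) | CC1=C[C@@H](O[Si](C(C)C)(C(C)C)C(C)C)[C@@H]4C(C)C(=O)OC[C@@]4(CCCCl)[C@@]12CC[C@]3(CCOC3=O)O2 | intermediate
28 | potassium enolate of 27 (C4=C19 enolate) | [K+].CC1=C[C@@H](O[Si](C(C)C)(C(C)C)C(C)C)[C@@H]4C(C)=C([O-])OC[C@@]4(CCCCl)[C@@]12CC[C@]3(CCOC3=O)O2 | intermediate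
29 | tricyclic 6β-O-TIPS ether: rings A and B cis-fused, 19,20-lactone, C-18 α, C7=C8 | CC1=C[C@@H](O[Si](C(C)C)(C(C)C)C(C)C)[C@H]2[C@]3(CCC[C@]2(C)C(=O)OC3)[C@@]12CC[C@]1(CCOC1=O)O2 | intermediate
30 | 7,8-didehydro target (6β-OH, C7=C8) | CC1=C[C@@H](O)[C@H]2[C@]3(CCC[C@]2(C)C(=O)OC3)[C@@]12CC[C@]1(CCOC1=O)O2 | intermediate
31 | CNP0393616.2 | C[C@@H]1C[C@@H](O)[C@H]2[C@]3(CCC[C@]2(C)C(=O)OC3)[C@@]12CC[C@]1(CCOC1=O)O2 | target

**Count and risks**

Total steps: 20. Longest linear sequence: 18 (steps 1–8 and 11–20; steps 9 and 10 prepare selenone 17).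

Step 11. The catalyst may fail to override the substrate's own facial preference at C-13, or the hindered enolate may add so slowly that the adduct eliminates benzeneseleninic acid before it lactonises. The fallback sets out from 13 and uses enantioselective phase-transfer C-alkylation (N-(9-anthracenylmethyl)cinchonidinium bromide, CsOH·H2O, toluene, −40 °C) with 2-iodoethyl 4-methoxybenzyl ether. This gives the 13-[2-(4-methoxybenzyloxy)ethyl] keto ester F1. DDQ in CH2Cl2/pH 7 buffer frees the 13-(2-hydroxyethyl) keto ester F2, and TsOH (cat.) in toluene at 50 °C closes the lactone with loss of tert-butanol, returning to the route at 19. C-13 is then set in a chiral ammonium ion pair with an sp3 electrophile, and the ring oxygen comes from the side chain, so neither the conjugate addition nor the displacement at selenium is required.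

Step 20. Hydrogen may be delivered to the α face (competing coordination of iridium to O-9, shielding of the β face by C-11), or the hindered alkene may resist reduction, because the product carries an axial C-17 syn to C-1. The fallback sets out from 30. Silylation with (HMe2Si)2NH gives the 6-O-dimethylsilyl ether F3. Intramolecular hydrosilylation (Pt2[(CH2=CHSiMe2)2O]3, toluene, 60 °C) should give the cis-fused 8β-silyl oxasilolane F4, with silicon on C-8 and hydrogen on C-7 delivered from the tethered β face. Alkoxide-assisted protodesilylation (KOC(CH3)3, wet DMSO, then acidic work-up to re-close any opened lactone) replaces silicon by hydrogen with retention and returns to the route at 31. The face is then fixed by a covalent tether and not by catalyst binding.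

Step 6. The bulky dianion may deprotonate C-6 or add 1,4 instead of 1,2 at the hindered C-9 carbonyl, or the tertiary aldolate may revert on work-up. The fallback sets out from 8. The smaller lithium enolate of ethyl acetate (LiN(iPr)2, EtOAc, CeCl3, THF, −78 °C) adds 1,2 to give the ethyl (9α-hydroxy)acetate F5. A crossed Claisen condensation with excess LiCH2CO2C(CH3)3 (THF, −78 → 0 °C) then builds the β-keto ester and returns to the route at 11.

Further compounds
F1 | step 11 | 13-[2-(4-methoxybenzyloxy)ethyl] keto ester | CC1=C[C@@H](O[Si](C(C)C)(C(C)C)C(C)C)[C@H](C(C)=C)[C@](CO[Si](C)(C)C(C)(C)C)(CCCCl)[C@@]12CC(=O)[C@@](CCOCc3ccc(OC)cc3)(C(=O)OC(C)(C)C)O2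
F2 | step 11 | 13-(2-hydroxyethyl) keto ester | CC1=C[C@@H](O[Si](C(C)C)(C(C)C)C(C)C)[C@H](C(C)=C)[C@](CO[Si](C)(C)C(C)(C)C)(CCCCl)[C@@]12CC(=O)[C@@](CCO)(C(=O)OC(C)(C)C)O2
F3 | step 20 | 6-O-dimethylsilyl ether | CC1=C[C@@H](O[SiH](C)C)[C@H]2[C@]3(CCC[C@]2(C)C(=O)OC3)[C@@]12CC[C@]1(CCOC1=O)O2
F4 | step 20 | cis-fused 8β-silyl oxasilolane | C[C@]15C[C@@H](O[Si]5(C)C)[C@H]2[C@]3(CCC[C@]2(C)C(=O)OC3)[C@@]12CC[C@]1(CCOC1=O)O2
F5 | step 6 | ethyl (9α-hydroxy)acetate | CC1=C[C@@H](O[Si](C(C)C)(C(C)C)C(C)C)[C@H](C(C)=C)[C@](CO[Si](C)(C)C(C)(C)C)(CCCCl)[C@@]1(O)CC(=O)OCC
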